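## Retrosynthetic overview

1. Numbering: ring A = C1–C5 + C10, ring B = C5–C10 (C8=C9), chain C11–C16 with C24 (CH2OH) on C13, lactone C17/C18/C19(=O)/O/C25.
2. C13=C14 (Z) is cut by a Z-selective Wittig olefination into α-silyloxy ketone 19 (rings A/B, C11–C13, C24) and lactone phosphonium salt 32 (C14–C19, C25); C16 and C17 of 32 come from one Evans syn-aldol, and the butanolide ring is closed in step 17.
3. 19 goes back through allylic bromide 15 to the bicyclic β-keto ester 11; its C8 oxygen becomes the C8 methyl group (enol phosphate, then cuprate) and its ester carbon is C11.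
4. Key disconnection, 11 ⇒ oxolane enol ether 10: the C5–O bond ionises, the C4–C10 bond of a 1,2,2-trimethylcyclopentane shifts to C5 (ring A grows from five to six atoms), and the released β-keto ester enol closes ring B at C10. The enabling feature is that the ring-fusion methine C5 lies between the two quaternary carbons C4 (gem-dimethyl) and C10 (methyl) and stands 1,4 to the C8 oxygen of the C8–C9–C11 keto ester, so ring A can be folded back to a cyclopentane with C5 outside the ring while the enol oxygen serves as tether and leaving group.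
5. 10 ⇒ epoxide 7 + methyl acetoacetate 8, and 7 ⇒ (1S,3R)-camphoric acid 1; ring order: cyclopentane (chiral pool) → temporary oxolane (step 6) → rings A and B together (step 7).

Key step: step 7

Remark: (1S,3R)-camphoric acid 1 is taken to be a purchasable chiral-pool acid; C9 of keto ester 11 is an epimerising β-keto ester carbon and is drawn as one epimer. In names, Dr = (4aS,8aS)-2,5,5,8a-tetramethyl-3,4,4a,5,6,7,8,8a-octahydronaphthalen-1-yl and TBS = tert-butyldimethylsilyl.

## Route

Step 1
Reactants: 1 (1S,3R)-camphoric acid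
Product: 2 dimethyl (1S,3R)-1,2,2-trimethylcyclopentane-1,3-dicarboxylate
Conditions: MeI, K2CO3, DMF, rt
Reagents that add atoms: iodomethane, CI
Why: O-alkylation of both carboxylates (SN2 at methyl) should esterify even the hindered tertiary acid, because no addition to its carbonyl group is needed.

Step 2
Reactants: 2 dimethyl (1S,3R)-camphorate
Product: 3 (1R,3S)-3-(methoxycarbonyl)-2,2,3-trimethylcyclopentane-1-carboxylic acid
Conditions: KOH (1.1 equiv), MeOH/H2O, 60 °C; then 1 M HCl
Reagents that add atoms: potassium hydroxide, [K+].[OH-]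
Why: Saponification should take place only at the secondary ester, since the tertiary ester is shielded by two quaternary carbons.

Step 3
Reactants: 3 mono acid
Product: 4 methyl (1S)-1,2,2-trimethylcyclopentane-1-carboxylate
Conditions: 9-mesityl-10-methylacridinium tetrafluoroborate (5 mol%), PhSSPh (10 mol%), i-Pr2NEt (20 mol%), CF3CH2OH, 450 nm LEDs, rt
Reagents that add atoms: none
Why: Photoredox hydrodecarboxylation (carboxylate oxidation, loss of CO2, hydrogen transfer from thiophenol to the secondary radical) should remove the unwanted carboxyl group; the stereocentre that is lost is not needed and the quaternary one is untouched.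

Step 4
Reactants: 4 methyl (1S)-1,2,2-trimethylcyclopentane-1-carboxylate
Product: 5 2-chloro-1-[(1S)-1,2,2-trimethylcyclopentyl]ethan-1-one
Conditions: ICH2Cl, MeLi·LiBr, THF/Et2O, −78 °C; AcOH, −78 °C → rt
Reagents that add atoms: chloroiodomethane, ClCI
Why: Carbenoid homologation of an ester to an α-chloroketone: chloromethyllithium (from Li–I exchange) adds once, because the tetrahedral lithium alkoxide survives at −78 °C until the acid quench.

Step 5
Reactants: 5 chloromethyl ketone
Product: 7 (2R)-2-[(1S)-1,2,2-trimethylcyclopentyl]oxirane, via chlorohydrin 6 (not isolated)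
Conditions: (R)-2-methyl-CBS-oxazaborolidine (10 mol%), BH3·SMe2, THF, −20 °C → rt; MeOH; then 2 M NaOH, rt
Reagents that add atoms: none
Why: Corey–Bakshi–Shibata reduction with the tertiary alkyl group as the large and CH2Cl as the small substituent should give the (R)-chlorohydrin under reagent control (new stereocentre, the future C5), which closes to the epoxide by internal Williamson displacement without touching that centre.

Step 6
Reactants: 7 epoxide; 8 methyl acetoacetate
Product: 10 methyl (2E)-2-[(5S)-5-[(1S)-1,2,2-trimethylcyclopentyl]oxolan-2-ylidene]acetate, via hydroxy keto ester 9 (not isolated)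
Conditions: 8, NaH then n-BuLi, THF, 0 °C; 7, 0 → 40 °C; 1 M HCl; then TFA (cat.), CH2Cl2, rt
Reagents that add atoms: none
Why: The γ-carbon of the acetoacetate dianion should open the epoxide at its CH2 terminus (the carbinol centre is untouched; its descriptor changes from R to S only through the priority rules), and the γ-hydroxy ketone should close to the hemiketal and dehydrate into conjugation to give the 2-alkylidene oxolane, whose olefin geometry is erased in step 7.

Step 7
Reactants: 10 oxolane enol ether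
Product: 11 methyl (1R,4aS,8aS)-5,5,8a-trimethyl-2-oxodecahydronaphthalene-1-carboxylate
Conditions: SnCl4 (1.5 equiv), CH2Cl2 (0.01 M), −78 °C → rt
Reagents that add atoms: none
Why: Proposed new method: SnCl4 binds the ester carbonyl of the vinylogous carbonate and makes the ring oxygen a leaving group (it departs as the tin enolate of a β-keto ester), so the secondary C5–O bond should ionise with synchronous anti-periplanar 1,2-shift of the C4–C10 bond (Wagner–Meerwein ring expansion of the cyclopentane to ring A, driven by the secondary → tertiary change), and the tertiary C10 cation is then captured by carbon C9 of its own tethered enolate. The closest known reaction types are the Lewis-acid O→C rearrangement of cyclic enol ethers (Petasis–Ferrier type), the boron trihalide opening of 2-alkylidene oxolanes at C5, the solvolytic ring expansion of 1-(1-methylcyclopentyl)alkyl sulfonates and the SnCl4 cyclisation of monocyclic β-keto esters of the α-cyclogeranyl type to this same bicyclic skeleton. Ring A is closed by the 1,2-alkyl shift (five → six atoms), ring B by a 6-endo cation–olefin closure in which both enol carbons C8 and C9 end in the ring. C5 is set by inversion (C4 enters anti to the leaving oxygen, so the (5S) carbinol centre from step 5 becomes the 5α-H centre), C10 by attack of C9 anti to the migrating C4 through a chair with the C5 chain equatorial, for which the (1S) cyclopentane centre is the matched one (trans fusion), and C9 is an epimerisable centre that becomes sp2 in step 8. The step needs migration of the quaternary C4 rather than of C1 or methyl (the better migrating group, held anti to the C–O bond) and C- rather than O-alkylation of the enolate (an O-alkylated tertiary enol ether can re-ionise under SnCl4, the C–C bond cannot); the step is a pure isomerisation.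

Step 8
Reactants: 11 bicyclic β-keto ester
Product: 12 methyl (4aS,8aS)-2-[(diethoxyphosphoryl)oxy]-5,5,8a-trimethyl-3,4,4a,5,6,7,8,8a-octahydronaphthalene-1-carboxylate
Conditions: NaH, (EtO)2P(O)Cl, Et2O, 0 °C
Reagents that add atoms: diethyl chlorophosphate, CCOP(=O)(Cl)OCC
Why: O-phosphorylation of the sodium enolate of the β-keto ester should fix the double bond between C8 and C9 regiospecifically.

Step 9
Reactants: 12 enol phosphate
Product: 13 methyl Dr-carboxylate [methyl (4aS,8aS)-2,5,5,8a-tetramethyl-3,4,4a,5,6,7,8,8a-octahydronaphthalene-1-carboxylate]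
Conditions: Me2CuLi (from CuI and MeLi), Et2O, −78 → −20 °C
Reagents that add atoms: lithium dimethylcuprate, [Li+].C[Cu-]C
Why: Addition–elimination of the cuprate on the β-phosphoryloxy enoate should install the C8 methyl group without moving the double bond (enol phosphate/cuprate method for β-methyl enoates).

Step 10
Reactants: 13 enoate
Product: 14 Dr-methanol [(4aS,8aS)-Dr-CH2OH]
Conditions: i-Bu2AlH, toluene, −78 °C → rt; aq. KNaC4H4O6
Reagents that add atoms: none
Why: 1,2-Reduction of the hindered conjugated ester with the aluminium hydride should give the primary allylic alcohol.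

Step 11
Reactants: 14 allylic alcohol
Product: 15 Dr-CH2Br [(4aS,8aS)-1-(bromomethyl)-2,5,5,8a-tetramethyl-3,4,4a,5,6,7,8,8a-octahydronaphthalene]
Conditions: PBr3, pyridine (cat.), Et2O, 0 °C
Reagents that add atoms: phosphorus tribromide, BrP(Br)Br
Why: Bromination of the primary allylic alcohol via its phosphite should proceed without allylic transposition, because the SN2′ position is a fully substituted carbon.

Step 12
Reactants: 16 1-[(tert-butyldimethylsilyl)oxy]propan-2-one
Product: 17 1-[(tert-butyldimethylsilyl)oxy]propan-2-one N,N-dimethylhydrazone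
Conditions: Me2NNH2, AcOH (cat.), EtOH, rt
Reagents that add atoms: 1,1-dimethylhydrazine, CN(C)N
Why: Simple condensation of the ketone with the hydrazine should give the hydrazone needed for regiocontrolled α′-alkylation.

Step 13
Reactants: 15 allylic bromide; 17 hydrazone
Product: 19 1-[(tert-butyldimethylsilyl)oxy]-4-Dr-butan-2-one, via alkylated hydrazone 18 (not isolated)
Conditions: 17, LiN(i-Pr)2, THF, 0 °C; 15, −78 °C → rt; then sat. aq. oxalic acid, Et2O, rt
Reagents that add atoms: water, O
Why: Corey–Enders hydrazone alkylation: kinetic deprotonation at the methyl group gives the azaenolate, which should displace the primary allylic bromide (SN2, forming C11–C12), and mild two-phase hydrolysis frees the ketone with the silyl ether intact.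

Step 14
Reactants: 20 4-(tert-butoxy)-4-oxobutanoic acid; 21 (4S)-4-benzyl-1,3-oxazolidin-2-one
Product: 23 tert-butyl 4-[(4S)-4-benzyl-2-oxo-1,3-oxazolidin-3-yl]-4-oxobutanoate, via mixed pivalic anhydride 22 (not isolated)
Conditions: t-BuCOCl, Et3N, THF, −20 °C; then 21, LiCl, rt
Reagents that add atoms: none
Why: N-Acylation of the oxazolidinone by the mixed anhydride should occur at the unhindered succinyl carbonyl.

Step 15
Reactants: 23 imide; 24 3-(benzyloxy)propanal
Product: 26 tert-butyl (3S,4R)-3-{[(4S)-4-benzyl-2-oxo-1,3-oxazolidin-3-yl]carbonyl}-6-(benzyloxy)-4-hydroxyhexanoate, via boron enolate 25 (not isolated)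
Conditions: n-Bu2BOTf, i-Pr2NEt, CH2Cl2, −78 → 0 °C; 24, −78 → 0 °C; pH 7 buffer, MeOH, H2O2
Reagents that add atoms: none
Why: Evans syn-aldol: the Z-boron enolate should react through a Zimmerman–Traxler chair on the face opposite the benzyl group, setting C17 and C16 (both R in the target) in one step, while the tert-butyl ester cannot lactonise with the new hydroxyl.

Step 16
Reactants: 26 aldol adduct
Product: 27 tert-butyl (3S,4R)-3-{[(4S)-4-benzyl-2-oxo-1,3-oxazolidin-3-yl]carbonyl}-6-(benzyloxy)-4-[(tert-butyldimethylsilyl)oxy]hexanoate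
Conditions: TBSOTf, 2,6-lutidine, CH2Cl2, −78 → 0 °C
Reagents that add atoms: tert-butyldimethylsilyl trifluoromethanesulfonate, CC(C)(C)[Si](C)(C)OS(=O)(=O)C(F)(F)F
Why: Silylation of the secondary hydroxyl should block C16–O so that only the primary oxygen can lactonise later.

Step 17
Reactants: 27 silyl ether
Product: 29 (4R)-4-[(1R)-3-(benzyloxy)-1-[(tert-butyldimethylsilyl)oxy]propyl]oxolan-2-one, via hydroxy ester 28 (not isolated)
Conditions: LiBH4, MeOH (1 equiv), THF, 0 °C; then TFA, CH2Cl2, 0 °C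
Reagents that add atoms: none
Why: Reductive cleavage of the imide should give the primary alcohol (auxiliary recovered), and brief anhydrous acid then removes the tert-butyl group and closes the γ-lactone onto that primary hydroxyl, the secondary oxygen being silylated.

Step 18
Reactants: 29 benzyl ether
Product: 30 (4R)-4-[(1R)-1-[(tert-butyldimethylsilyl)oxy]-3-hydroxypropyl]oxolan-2-one
Conditions: H2 (1 atm), Pd/C, EtOAc, rt
Reagents that add atoms: none
Why: Hydrogenolysis of the benzyl ether should leave the lactone and the silyl ether untouched, and this fragment has no olefin.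

Step 19
Reactants: 30 alcohol
Product: 31 (4R)-4-[(1R)-1-[(tert-butyldimethylsilyl)oxy]-3-iodopropyl]oxolan-2-one
Conditions: I2, PPh3, imidazole, CH2Cl2, 0 °C → rt
Reagents that add atoms: iodine, [I][I]
Why: Appel-type iodination of the primary alcohol (SN2 on the alkoxyphosphonium ion) should not affect the stereocentres.

Step 20
Reactants: 31 iodide
Product: 32 [(3R)-3-[(tert-butyldimethylsilyl)oxy]-3-[(3R)-5-oxooxolan-3-yl]propyl]triphenylphosphonium iodide
Conditions: PPh3, MeCN, 80 °C
Reagents that add atoms: triphenylphosphine, c1ccc(cc1)P(c1ccccc1)c1ccccc1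
Why: SN2 quaternisation of the phosphine by the primary iodide should give the Wittig salt.

Step 21
Reactants: 19 α-silyloxy ketone; 32 phosphonium iodide
Product: 34 (4R)-4-[(1R,3Z)-1-[(tert-butyldimethylsilyl)oxy]-4-{[(tert-butyldimethylsilyl)oxy]methyl}-6-Dr-hex-3-en-1-yl]oxolan-2-one, via ylide 33 (not isolated)
Conditions: 32, NaN(SiMe3)2, THF, −78 °C; then 19, THF/HMPA, −78 °C → rt
Reagents that add atoms: none
Why: Z-selective Wittig olefination of an α-alkoxy ketone with a non-stabilised ylide should place the oxygenated CH2 group cis to the new chain (Z-trisubstituted olefin); the ylide is formed at −78 °C, where the phosphonium α-protons are far more acidic than those of the lactone.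

Step 22
Reactants: 34 bis-silyl ether
Product: 35 (4R)-4-[(1R,3Z)-1-hydroxy-4-(hydroxymethyl)-6-Dr-hex-3-en-1-yl]oxolan-2-one (CNP0164639.2)
Conditions: HF·pyridine, pyridine, THF, 0 °C → rt
Reagents that add atoms: none
Why: Buffered fluoride desilylation should free both hydroxyls under mildly acidic conditions, which avoid alkoxide-driven translactonisation to the C16 oxygen.

## Compound list

1 | (1S,3R)-1,2,2-trimethylcyclopentane-1,3-dicarboxylic acid (camphoric acid) | C[C@]1(C(O)=O)CC[C@@H](C(O)=O)C1(C)C | starting material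
2 | dimethyl (1S,3R)-1,2,2-trimethylcyclopentane-1,3-dicarboxylate | C[C@]1(C(=O)OC)CC[C@@H](C(=O)OC)C1(C)C | intermediate
3 | (1R,3S)-3-(methoxycarbonyl)-2,2,3-trimethylcyclopentane-1-carboxylic acid | C[C@]1(C(=O)OC)CC[C@@H](C(O)=O)C1(C)C | intermediate
4 | methyl (1S)-1,2,2-trimethylcyclopentane-1-carboxylate | C[C@]1(C(=O)OC)CCCC1(C)C | intermediate
5 | 2-chloro-1-[(1S)-1,2,2-trimethylcyclopentyl]ethan-1-one | C[C@]1(C(=O)CCl)CCCC1(C)C | intermediate
6 | (1R)-2-chloro-1-[(1S)-1,2,2-trimethylcyclopentyl]ethan-1-ol | C[C@]1([C@@H](O)CCl)CCCC1(C)C | intermediate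
7 | (2R)-2-[(1S)-1,2,2-trimethylcyclopentyl]oxirane | C[C@]1([C@@H]2CO2)CCCC1(C)C | intermediate
8 | methyl acetoacetate | COC(=O)CC(C)=O | starting material
9 | methyl (6S)-6-hydroxy-3-oxo-6-[(1S)-1,2,2-trimethylcyclopentyl]hexanoate | COC(=O)CC(=O)CC[C@H](O)[C@@]1(C)CCCC1(C)C | intermediate
10 | methyl (2E)-2-[(5S)-5-[(1S)-1,2,2-trimethylcyclopentyl]oxolan-2-ylidene]acetate | COC(=O)/C=C1\CC[C@H](O1)[C@@]2(C)CCCC2(C)C | intermediate
11 | methyl (1R,4aS,8aS)-5,5,8a-trimethyl-2-oxodecahydronaphthalene-1-carboxylate | O=C1[C@H](C(=O)OC)[C@@]2(C)CCCC(C)(C)[C@@H]2CC1 | intermediate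
12 | methyl (4aS,8aS)-2-[(diethoxyphosphoryl)oxy]-5,5,8a-trimethyl-3,4,4a,5,6,7,8,8a-octahydronaphthalene-1-carboxylate | CCOP(=O)(OCC)OC1=C(C(=O)OC)[C@@]2(C)CCCC(C)(C)[C@@H]2CC1 | intermediate
13 | methyl (4aS,8aS)-2,5,5,8a-tetramethyl-3,4,4a,5,6,7,8,8a-octahydronaphthalene-1-carboxylate | CC1=C(C(=O)OC)[C@@]2(C)CCCC(C)(C)[C@@H]2CC1 | intermediate
14 | [(4aS,8aS)-2,5,5,8a-tetramethyl-3,4,4a,5,6,7,8,8a-octahydronaphthalen-1-yl]methanol | CC1=C(CO)[C@@]2(C)CCCC(C)(C)[C@@H]2CC1 | intermediate
15 | (4aS,8aS)-1-(bromomethyl)-2,5,5,8a-tetramethyl-3,4,4a,5,6,7,8,8a-octahydronaphthalene | CC1=C(CBr)[C@@]2(C)CCCC(C)(C)[C@@H]2CC1 | intermediate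
16 | 1-[(tert-butyldimethylsilyl)oxy]propan-2-one | CC(=O)CO[Si](C)(C)C(C)(C)C | starting material
17 | 1-[(tert-butyldimethylsilyl)oxy]propan-2-one N,N-dimethylhydrazone | CC(CO[Si](C)(C)C(C)(C)C)=NN(C)C | intermediate
18 | 1-[(tert-butyldimethylsilyl)oxy]-4-Dr-butan-2-one N,N-dimethylhydrazone | CC1=C(CCC(CO[Si](C)(C)C(C)(C)C)=NN(C)C)[C@@]2(C)CCCC(C)(C)[C@@H]2CC1 | intermediate
19 | 1-[(tert-butyldimethylsilyl)oxy]-4-Dr-butan-2-one | CC1=C(CCC(=O)CO[Si](C)(C)C(C)(C)C)[C@@]2(C)CCCC(C)(C)[C@@H]2CC1 | intermediate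
20 | 4-(tert-butoxy)-4-oxobutanoic acid | OC(=O)CCC(=O)OC(C)(C)C | starting material
21 | (4S)-4-benzyl-1,3-oxazolidin-2-one | O=C1N[C@@H](Cc2ccccc2)CO1 | starting material
22 | 4-(tert-butoxy)-4-oxobutanoic 2,2-dimethylpropanoic anhydride | CC(C)(C)OC(=O)CCC(=O)OC(=O)C(C)(C)C | intermediate
23 | tert-butyl 4-[(4S)-4-benzyl-2-oxo-1,3-oxazolidin-3-yl]-4-oxobutanoate | CC(C)(C)OC(=O)CCC(=O)N1[C@@H](Cc2ccccc2)COC1=O | intermediate
24 | 3-(benzyloxy)propanal | O=CCCOCc1ccccc1 | starting material
25 | Z-(dibutylboryl) enolate of 23 | CCCCB(CCCC)O/C(=C\CC(=O)OC(C)(C)C)N1[C@@H](Cc2ccccc2)COC1=O | intermediate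
26 | tert-butyl (3S,4R)-3-{[(4S)-4-benzyl-2-oxo-1,3-oxazolidin-3-yl]carbonyl}-6-(benzyloxy)-4-hydroxyhexanoate | CC(C)(C)OC(=O)C[C@H](C(=O)N1[C@@H](Cc2ccccc2)COC1=O)[C@H](O)CCOCc1ccccc1 | intermediate
27 | tert-butyl (3S,4R)-3-{[(4S)-4-benzyl-2-oxo-1,3-oxazolidin-3-yl]carbonyl}-6-(benzyloxy)-4-[(tert-butyldimethylsilyl)oxy]hexanoate | CC(C)(C)OC(=O)C[C@H](C(=O)N1[C@@H](Cc2ccccc2)COC1=O)[C@H](O[Si](C)(C)C(C)(C)C)CCOCc1ccccc1 | intermediate
28 | tert-butyl (3R,4R)-6-(benzyloxy)-4-[(tert-butyldimethylsilyl)oxy]-3-(hydroxymethyl)hexanoate | CC(C)(C)OC(=O)C[C@H](CO)[C@H](O[Si](C)(C)C(C)(C)C)CCOCc1ccccc1 | intermediate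
29 | (4R)-4-[(1R)-3-(benzyloxy)-1-[(tert-butyldimethylsilyl)oxy]propyl]oxolan-2-one | O=C1C[C@H](CO1)[C@H](O[Si](C)(C)C(C)(C)C)CCOCc1ccccc1 | intermediate
30 | (4R)-4-[(1R)-1-[(tert-butyldimethylsilyl)oxy]-3-hydroxypropyl]oxolan-2-one | O=C1C[C@H](CO1)[C@H](O[Si](C)(C)C(C)(C)C)CCO | intermediate
31 | (4R)-4-[(1R)-1-[(tert-butyldimethylsilyl)oxy]-3-iodopropyl]oxolan-2-one | O=C1C[C@H](CO1)[C@H](O[Si](C)(C)C(C)(C)C)CCI | intermediate
32 | [(3R)-3-[(tert-butyldimethylsilyl)oxy]-3-[(3R)-5-oxooxolan-3-yl]propyl]triphenylphosphonium iodide | O=C1C[C@H](CO1)[C@H](O[Si](C)(C)C(C)(C)C)CC[P+](c1ccccc1)(c1ccccc1)c1ccccc1.[I-] | intermediate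
33 | [(3R)-3-[(tert-butyldimethylsilyl)oxy]-3-[(3R)-5-oxooxolan-3-yl]propylidene]triphenylphosphorane | O=C1C[C@H](CO1)[C@H](O[Si](C)(C)C(C)(C)C)CC=P(c1ccccc1)(c1ccccc1)c1ccccc1 | intermediate
34 | (4R)-4-[(1R,3Z)-1-[(tert-butyldimethylsilyl)oxy]-4-{[(tert-butyldimethylsilyl)oxy]methyl}-6-Dr-hex-3-en-1-yl]oxolan-2-one | CC1=C(CC/C(=C/C[C@@H](O[Si](C)(C)C(C)(C)C)[C@H]2COC(=O)C2)CO[Si](C)(C)C(C)(C)C)[C@@]3(C)CCCC(C)(C)[C@@H]3CC1 | intermediate
35 | (4R)-4-[(1R,3Z)-1-hydroxy-4-(hydroxymethyl)-6-[(4aS,8aS)-2,5,5,8a-tetramethyl-3,4,4a,5,6,7,8,8a-octahydronaphthalen-1-yl]hex-3-en-1-yl]oxolan-2-one | CC1=C(CC/C(=C/C[C@@H](O)[C@H]2COC(=O)C2)CO)[C@@]2(C)CCCC(C)(C)[C@@H]2CC1 | target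

## Step count and risks

Total step count: 22. Longest linear sequence: 14 steps (steps 1–11, 13, 21, 22, from camphoric acid 1).

Steps most likely to fail:

1. Step 7 (proposed new method). The secondary C5–O bond may fail to ionise. The C10 cation may lose H-5 to the achiral tetrasubstituted C5=C10 olefin, which would reclose with loss of enantiomeric purity. A shift of C1 or of the methyl group may compete with the C4 shift. Fallback (known chemistry, the ring expansion is separated from the ring B closure): it sets out from epoxide 7. BF3·OEt2 in CH2Cl2 at −78 °C (Lewis-acid epoxide rearrangement with 1,2-alkyl shift, the usual behaviour of an epoxide flanked by a quaternary carbon) should give, after loss of a proton from C1, [(1S)-2,6,6-trimethylcyclohex-2-en-1-yl]methanol F1. I2/PPh3/imidazole converts it into (6S)-6-(iodomethyl)-1,5,5-trimethylcyclohex-1-ene F2. Alkylation of the dianion of methyl acetoacetate 8 (THF/HMPA) gives methyl 3-oxo-5-[(1S)-2,6,6-trimethylcyclohex-2-en-1-yl]pentanoate F3. The SnCl4 cyclisation of this monocyclic β-keto ester (protonation of the ring olefin, closure of ring B only, C5 directing the trans fusion) comes back to the route at 11.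

2. Step 4. The thermally fragile carbenoid may decompose faster than it adds to the doubly hindered ester carbonyl. Fallback: it sets out from ester 4. Reduction with i-Bu2AlH at −78 °C gives (1S)-1,2,2-trimethylcyclopentane-1-carbaldehyde F4. Corey–Chaykovsky methylenation (Me3S+ I−, n-BuLi, THF) gives epoxide 7 together with its epimer (2S)-2-[(1S)-1,2,2-trimethylcyclopentyl]oxirane F5. Jacobsen hydrolytic kinetic resolution with the (R,R)-Co(salen) acetate complex of trivalent cobalt and 0.55 equiv of water hydrolyses F5 and leaves 7, where the fallback rejoins the route.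

3. Step 21. The ylide or the amide base may attack or enolise the lactone, and the Z-selectivity may erode with the branched ylide. Fallback (olefination before the aldol, lactone built last): it sets out from ketone 19. Wittig olefination with the ylide of commercial [2-(1,3-dioxolan-2-yl)ethyl]triphenylphosphonium bromide (a plain non-stabilised ylide, no lactone present) gives 2-[(2Z)-3-{[(tert-butyldimethylsilyl)oxy]methyl}-5-Dr-pent-2-en-1-yl]-1,3-dioxolane F6. Acetal exchange with catalytic I2 in acetone gives (3Z)-4-{[(tert-butyldimethylsilyl)oxy]methyl}-6-Dr-hex-3-enal F7, which is used at once in the boron aldol with imide 23 (conditions of step 15) to give tert-butyl (3S,4R,6Z)-3-{[(4S)-4-benzyl-2-oxo-1,3-oxazolidin-3-yl]carbonyl}-7-{[(tert-butyldimethylsilyl)oxy]methyl}-4-hydroxy-9-Dr-non-6-enoate F8. Silylation (TBSOTf, 2,6-lutidine) gives its 4-O-TBS ether, tert-butyl (3S,4R,6Z)-3-{[(4S)-4-benzyl-2-oxo-1,3-oxazolidin-3-yl]carbonyl}-4-[(tert-butyldimethylsilyl)oxy]-7-{[(tert-butyldimethylsilyl)oxy]methyl}-9-Dr-non-6-enoate F9. LiBH4 and then brief TFA (conditions of step 17) close the lactone and come back to the route at 34.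

Further compounds
F1 | step 7 | [(1S)-2,6,6-trimethylcyclohex-2-en-1-yl]methanol | OC[C@@H]1C(C)=CCCC1(C)C
F2 | step 7 | (6S)-6-(iodomethyl)-1,5,5-trimethylcyclohex-1-ene | IC[C@@H]1C(C)=CCCC1(C)C
F3 | step 7 | methyl 3-oxo-5-[(1S)-2,6,6-trimethylcyclohex-2-en-1-yl]pentanoate | COC(=O)CC(=O)CC[C@@H]1C(C)=CCCC1(C)C
F4 | step 4 | (1S)-1,2,2-trimethylcyclopentane-1-carbaldehyde | C[C@]1(C=O)CCCC1(C)C
F5 | step 4 | (2S)-2-[(1S)-1,2,2-trimethylcyclopentyl]oxirane | C[C@]1([C@H]2CO2)CCCC1(C)C
F6 | step 21 | 2-[(2Z)-3-{[(tert-butyldimethylsilyl)oxy]methyl}-5-[(4aS,8aS)-2,5,5,8a-tetramethyl-3,4,4a,5,6,7,8,8a-octahydronaphthalen-1-yl]pent-2-en-1-yl]-1,3-dioxolane | CC1=C(CC/C(=C/CC2OCCO2)CO[Si](C)(C)C(C)(C)C)[C@@]3(C)CCCC(C)(C)[C@@H]3CC1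
F7 | step 21 | (3Z)-4-{[(tert-butyldimethylsilyl)oxy]methyl}-6-[(4aS,8aS)-2,5,5,8a-tetramethyl-3,4,4a,5,6,7,8,8a-octahydronaphthalen-1-yl]hex-3-enal | CC1=C(CC/C(=C/CC=O)CO[Si](C)(C)C(C)(C)C)[C@@]2(C)CCCC(C)(C)[C@@H]2CC1
F8 | step 21 | tert-butyl (3S,4R,6Z)-3-{[(4S)-4-benzyl-2-oxo-1,3-oxazolidin-3-yl]carbonyl}-7-{[(tert-butyldimethylsilyl)oxy]methyl}-4-hydroxy-9-[(4aS,8aS)-2,5,5,8a-tetramethyl-3,4,4a,5,6,7,8,8a-octahydronaphthalen-1-yl]non-6-enoate | CC1=C(CC/C(=C/C[C@@H](O)[C@H](CC(=O)OC(C)(C)C)C(=O)N2[C@@H](Cc3ccccc3)COC2=O)CO[Si](C)(C)C(C)(C)C)[C@@]4(C)CCCC(C)(C)[C@@H]4CC1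
F9 | step 21 | tert-butyl (3S,4R,6Z)-3-{[(4S)-4-benzyl-2-oxo-1,3-oxazolidin-3-yl]carbonyl}-4-[(tert-butyldimethylsilyl)oxy]-7-{[(tert-butyldimethylsilyl)oxy]methyl}-9-[(4aS,8aS)-2,5,5,8a-tetramethyl-3,4,4a,5,6,7,8,8a-octahydronaphthalen-1-yl]non-6-enoate | CC1=C(CC/C(=C/C[C@@H](O[Si](C)(C)C(C)(C)C)[C@H](CC(=O)OC(C)(C)C)C(=O)N2[C@@H](Cc3ccccc3)COC2=O)CO[Si](C)(C)C(C)(C)C)[C@@]4(C)CCCC(C)(C)[C@@H]4CC1
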